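**Plan**

1. The hard part is the chain, not a ring. Three identical C4(sp3)–C8(sp2) interflavan bonds must join four identical units exactly three times, at C8 and not C6, each 4β (3,4-trans). Every bond made is itself acid-labile.
2. The retrosynthesis cuts all three C4–C8 bonds at once. This gives four different monomers that branch off one short line from (−)-epicatechin: a C8-bromo-capped C4-thio "starter", a C4-oxy "O-extender", a C4-thio "S-extender" and a C4-H2 "terminator".
3. In the forward direction the chain is joined top-down (unit 1→2→3→4) in one flask by a soft, a hard and a soft activation cycle. The chain-end leaving group alternates S, O, S, so each incoming unit carries a C4 group that the promoter of its own cycle cannot ionise. No ring is formed, because all four chroman systems are bought.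
4. The enabling feature is that C4 of every unit is benzylic to a phloroglucinol-type A ring (O1, O5 and O7 are ortho/para to C4a), so a C4–S or C4–O bond ionises to a persistent cation. C8–H of the same ring is its only unhindered nucleophilic carbon. The C2 aryl group and O3 both lie on the α face of the C ring, which leaves the β face open.
5. Stereochemistry: the eight C2/C3 centres (all R) come with (−)-epicatechin. The three C4 centres (R,R,S in the target) are relayed from them by substrate control in the key step.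
6. Endgame: one transesterification removes four acetates, and one hydrogenolysis removes sixteen benzyl groups and the bromine cap.

Key step: step 7

Assumption: the SMILES is read as epicatechin-(4β→8)-epicatechin-(4β→8)-epicatechin-(4β→8)-epicatechin, with 2R,3R in all four units and 4R,4R,4S at the three interflavan carbons. The descriptors α/β follow the usual flavan drawing, in which the C2 aryl group and O3 of epicatechin are α. Abbreviations: Xy = 2,6-dimethylphenyl; E = a 3-O-acetyl-5,7,3′,4′-tetra-O-benzylepicatechin unit; TTBP = 2,4,6-tri-tert-butylpyrimidine.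

**Route**

Step 1
Reactants: 1 (−)-epicatechin
Product: 2 5,7,3′,4′-tetra-O-benzyl-(−)-epicatechin (2R,3R; 3-OH free)
Conditions: BnBr (4.4 equiv), K2CO3, DMF, 0 °C → rt, Ar
Reagents that add atoms: benzyl bromide, BrCc1ccccc1
Why: Williamson ether synthesis, in which K2CO3 deprotonates only the four phenols, so the secondary 3-OH stays free and C2/C3 are not touched.

Step 2
Reactants: 2 5,7,3′,4′-tetra-O-benzyl-(−)-epicatechin
Product: 3 3-O-acetyl-5,7,3′,4′-tetra-O-benzyl-(−)-epicatechin (terminator)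
Conditions: Ac2O, DMAP (cat.), pyridine, rt
Reagents that add atoms: acetic anhydride, CC(=O)OC(C)=O
Why: DMAP-catalysed acylation of the only free hydroxyl group, with no stereocentre involved.

Step 3
Reactants: 3 terminator acetate
Product: 4 3-O-acetyl-5,7,3′,4′-tetra-O-benzyl-4β-(2-ethoxyethoxy)epicatechin (O-extender; 3,4-trans)
Conditions: DDQ, 2-ethoxyethanol, CH2Cl2, rt
Reagents that add atoms: 2-ethoxyethanol, CCOCCO
Why: DDQ benzylic oxidation, in which hydride is taken from C4 (activated by O1, 5-OBn and 7-OBn) and the alcohol captures the cation from the β face, opposite the 3-OAc and C2 aryl groups, setting a 4β centre that is lost again later.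

Step 4
Reactants: 4 O-extender
Product: 5 3-O-acetyl-5,7,3′,4′-tetra-O-benzyl-4β-(2,6-dimethylphenylthio)epicatechin (S-extender)
Conditions: 2,6-Me2C6H3SH, BF3·OEt2 (cat.), CH2Cl2, −78 °C
Reagents that add atoms: 2,6-dimethylbenzenethiol, Cc1cccc(C)c1S
Why: Lewis acid-mediated SN1 exchange of O for S at C4, in which the thiol outcompetes every arene carbon for the cation and enters from the open β face.

Step 5
Reactants: 4 O-extender
Product: 6 3-O-acetyl-5,7,3′,4′-tetra-O-benzyl-8-bromo-4β-(2-ethoxyethoxy)epicatechin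
Conditions: NBS (1.0 equiv), CH2Cl2, −78 → −20 °C, dark
Reagents that add atoms: N-bromosuccinimide, O=C1CCC(=O)N1Br
Why: electrophilic aromatic bromination of the most electron-rich ring, which goes to C8 because C6 lies between two benzyloxy groups; the medium stays acid-free, so the C4 ether survives.

Step 6
Reactants: 6 8-bromo-4β-(2-ethoxyethoxy) acetate
Product: 7 3-O-acetyl-5,7,3′,4′-tetra-O-benzyl-8-bromo-4β-(2,6-dimethylphenylthio)epicatechin (starter)
Conditions: 2,6-Me2C6H3SH, BF3·OEt2 (cat.), CH2Cl2, −78 → −40 °C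
Reagents that add atoms: 2,6-dimethylbenzenethiol, Cc1cccc(C)c1S
Why: the same Lewis acid-mediated SN1 O-to-S exchange as in step 4, with β-face entry of the thiol and the aryl bromide as a spectator.

Step 7
Reactants: 7 starter; 4 O-extender; 5 S-extender; 3 terminator
Product: 13 protected tetramer 8-Br-E-(4β→8)-E-(4β→8)-E-(4β→8)-E (Br on C8 of the top unit; bottom unit C4H2), via starter C4 cation triflate 8 (not isolated), via dimer ether 9 (not isolated), via dimer C4 cation triflate 10 (not isolated), via trimer thioether 11 (not isolated), via trimer C4 cation triflate 12 (not isolated)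
Conditions: one flask, CH2Cl2, 4 Å MS: (i) 7, AgOTf then p-TolSCl (1.0 equiv each), −78 °C, 10 min; 4 (0.95 equiv) + TTBP, −78 → −40 °C; (ii) recool, 5 (0.90 equiv) + TTBP, then TMSOTf (0.95 equiv), −78 → −40 °C; (iii) recool, AgOTf then p-TolSCl (0.90 equiv each), −78 °C, 10 min; 3 (1.3 equiv) + TTBP, −78 → −20 °C; Et3N
Reagents that add atoms: none
Why: Proposed new method: in cycles 1 and 3 p-TolSOTf sulfenylates the chain-end C4–SXy sulfur and the thiosulfonium ion collapses, pushed by O1, 5-OBn and 7-OBn, to the mixed disulfide and the A-ring-stabilised C4 cation (held as its 3,4-cis acetoxonium form by the 3-OAc group), while in cycle 2 TMSOTf silylates the chain-end C4–OCH2CH2OEt oxygen and releases the same type of cation beside the silyl ether; in every cycle C8–H of the incoming unit then attacks the cation in a Friedel–Crafts alkylation and TTBP takes up the proton. The closest known reaction types are the thiophile-triggered C4–S/C8–H coupling of flavan-4-yl thioethers, the hard-Lewis-acid coupling of flavan-4-yl ethers with units that carry a spectator C4–SXy group, and the orthogonal and pre-activation one-pot assemblies of oligosaccharides; new are the flavan cation made in the absence of its nucleophile, the C4–O group as a spectator in a soft cycle, and the running of three cycles without isolation. No ring is closed, the step forms the three C4–C8 bonds only. Each of the three new C4 stereocentres is controlled by the C2/C3 pair of its own unit, since the C2 aryl group and the bridging 3-acetoxy group cover the α face and the arene must enter from the β face (3,4-trans). Chain length and sequence require that no activated species has a free C8–H and that no incoming unit is ionised in the cycle in which it enters, which is secured by the bromine on C8 of 7, by the alternation of leaving groups (4 brings a C4–O bond into a buffered soft cycle whose promoter is already spent, 5 brings a C4–S bond into a hard cycle, 3 brings no leaving group), by the slight deficit of each bifunctional unit, and by the two ortho methyl groups of the xylyl group, which shield sulfur against S-alkylation and thus against transfer of the thio group. Attack at C8 and not at C6 follows from the position of C6 between two benzyloxy groups.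

Step 8
Reactants: 13 protected tetramer
Product: 14 8-bromo-hexadeca-O-benzyl tetramer tetrol (all four 3-OH free; all-4β→8)
Conditions: NaOMe (cat.), MeOH/THF, 40 °C
Reagents that add atoms: none
Why: Zemplén transesterification of the four secondary acetates; with every phenol benzylated no quinone methide can form, so C2, C3 and C4 are not epimerised.

Step 9
Reactants: 14 8-bromo-hexadeca-O-benzyl tetramer tetrol
Product: 15 epicatechin-(4β→8)-epicatechin-(4β→8)-epicatechin-(4β→8)-epicatechin (the target)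
Conditions: H2 (1 atm), Pd(OH)2/C, NaOAc (1.2 equiv), THF/MeOH/H2O, rt
Reagents that add atoms: none
Why: catalytic hydrogenolysis of sixteen aryl benzyl ethers together with hydrodehalogenation of C8–Br, with acetate buffering the HBr so that the acid-labile interflavan bonds of the free phenol survive and no stereocentre is touched.

**Compound list**

1 | (−)-epicatechin | Oc1cc(O)c2c(c1)O[C@H](c1ccc(O)c(O)c1)[C@H](O)C2 | starting material
2 | 5,7,3′,4′-tetra-O-benzyl-(−)-epicatechin | c1c(OCc3ccccc3)cc(OCc3ccccc3)c2c1O[C@H](c1ccc(OCc3ccccc3)c(OCc3ccccc3)c1)[C@H](O)C2 | intermediate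
3 | 3-O-acetyl-5,7,3′,4′-tetra-O-benzyl-(−)-epicatechin (terminator) | c1c(OCc3ccccc3)cc(OCc3ccccc3)c2c1O[C@H](c1ccc(OCc3ccccc3)c(OCc3ccccc3)c1)[C@H](OC(C)=O)C2 | intermediate
4 | 3-O-acetyl-5,7,3′,4′-tetra-O-benzyl-4β-(2-ethoxyethoxy)epicatechin (O-extender) | c1c(OCc3ccccc3)cc(OCc3ccccc3)c2c1O[C@H](c1ccc(OCc3ccccc3)c(OCc3ccccc3)c1)[C@H](OC(C)=O)[C@H]2OCCOCC | intermediate
5 | 3-O-acetyl-5,7,3′,4′-tetra-O-benzyl-4β-(2,6-dimethylphenylthio)epicatechin (S-extender) | c1c(OCc3ccccc3)cc(OCc3ccccc3)c2c1O[C@H](c1ccc(OCc3ccccc3)c(OCc3ccccc3)c1)[C@H](OC(C)=O)[C@H]2Sc1c(C)cccc1C | intermediate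
6 | 3-O-acetyl-5,7,3′,4′-tetra-O-benzyl-8-bromo-4β-(2-ethoxyethoxy)epicatechin | Brc1c(OCc3ccccc3)cc(OCc3ccccc3)c2c1O[C@H](c1ccc(OCc3ccccc3)c(OCc3ccccc3)c1)[C@H](OC(C)=O)[C@H]2OCCOCC | intermediate
7 | 3-O-acetyl-5,7,3′,4′-tetra-O-benzyl-8-bromo-4β-(2,6-dimethylphenylthio)epicatechin (starter) | Brc1c(OCc3ccccc3)cc(OCc3ccccc3)c2c1O[C@H](c1ccc(OCc3ccccc3)c(OCc3ccccc3)c1)[C@H](OC(C)=O)[C@H]2Sc1c(C)cccc1C | intermediate
8 | starter C4 cation triflate (drawn in the open benzylic form) | Brc1c(OCc3ccccc3)cc(OCc3ccccc3)c2c1O[C@H](c1ccc(OCc3ccccc3)c(OCc3ccccc3)c1)[C@H](OC(C)=O)[CH+]2.[O-]S(=O)(=O)C(F)(F)F | intermediate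
9 | dimer ether 8-Br-E-(4β→8)-E-4β-OCH2CH2OEt | Brc1c(OCc3ccccc3)cc(OCc3ccccc3)c2c1O[C@H](c1ccc(OCc3ccccc3)c(OCc3ccccc3)c1)[C@H](OC(C)=O)[C@H]2c1c(OCc3ccccc3)cc(OCc3ccccc3)c2c1O[C@H](c1ccc(OCc3ccccc3)c(OCc3ccccc3)c1)[C@H](OC(C)=O)[C@H]2OCCOCC | intermediate
10 | dimer C4 cation triflate (cation at C4 of the lower unit) | Brc1c(OCc3ccccc3)cc(OCc3ccccc3)c2c1O[C@H](c1ccc(OCc3ccccc3)c(OCc3ccccc3)c1)[C@H](OC(C)=O)[C@H]2c1c(OCc3ccccc3)cc(OCc3ccccc3)c2c1O[C@H](c1ccc(OCc3ccccc3)c(OCc3ccccc3)c1)[C@H](OC(C)=O)[CH+]2.[O-]S(=O)(=O)C(F)(F)F | intermediate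
11 | trimer thioether 8-Br-E-(4β→8)-E-(4β→8)-E-4β-SXy | Brc1c(OCc3ccccc3)cc(OCc3ccccc3)c2c1O[C@H](c1ccc(OCc3ccccc3)c(OCc3ccccc3)c1)[C@H](OC(C)=O)[C@H]2c1c(OCc3ccccc3)cc(OCc3ccccc3)c2c1O[C@H](c1ccc(OCc3ccccc3)c(OCc3ccccc3)c1)[C@H](OC(C)=O)[C@H]2c1c(OCc3ccccc3)cc(OCc3ccccc3)c2c1O[C@H](c1ccc(OCc3ccccc3)c(OCc3ccccc3)c1)[C@H](OC(C)=O)[C@H]2Sc1c(C)cccc1C | intermediate
12 | trimer C4 cation triflate (cation at C4 of the lowest unit) | Brc1c(OCc3ccccc3)cc(OCc3ccccc3)c2c1O[C@H](c1ccc(OCc3ccccc3)c(OCc3ccccc3)c1)[C@H](OC(C)=O)[C@H]2c1c(OCc3ccccc3)cc(OCc3ccccc3)c2c1O[C@H](c1ccc(OCc3ccccc3)c(OCc3ccccc3)c1)[C@H](OC(C)=O)[C@H]2c1c(OCc3ccccc3)cc(OCc3ccccc3)c2c1O[C@H](c1ccc(OCc3ccccc3)c(OCc3ccccc3)c1)[C@H](OC(C)=O)[CH+]2.[O-]S(=O)(=O)C(F)(F)F | intermediate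
13 | protected tetramer 8-Br-E-(4β→8)-E-(4β→8)-E-(4β→8)-E | Brc1c(OCc3ccccc3)cc(OCc3ccccc3)c2c1O[C@H](c1ccc(OCc3ccccc3)c(OCc3ccccc3)c1)[C@H](OC(C)=O)[C@H]2c1c(OCc3ccccc3)cc(OCc3ccccc3)c2c1O[C@H](c1ccc(OCc3ccccc3)c(OCc3ccccc3)c1)[C@H](OC(C)=O)[C@H]2c1c(OCc3ccccc3)cc(OCc3ccccc3)c2c1O[C@H](c1ccc(OCc3ccccc3)c(OCc3ccccc3)c1)[C@H](OC(C)=O)[C@H]2c1c(OCc3ccccc3)cc(OCc3ccccc3)c2c1O[C@H](c1ccc(OCc3ccccc3)c(OCc3ccccc3)c1)[C@H](OC(C)=O)C2 | intermediate
14 | 8-bromo-hexadeca-O-benzyl tetramer tetrol | Brc1c(OCc3ccccc3)cc(OCc3ccccc3)c2c1O[C@H](c1ccc(OCc3ccccc3)c(OCc3ccccc3)c1)[C@H](O)[C@H]2c1c(OCc3ccccc3)cc(OCc3ccccc3)c2c1O[C@H](c1ccc(OCc3ccccc3)c(OCc3ccccc3)c1)[C@H](O)[C@H]2c1c(OCc3ccccc3)cc(OCc3ccccc3)c2c1O[C@H](c1ccc(OCc3ccccc3)c(OCc3ccccc3)c1)[C@H](O)[C@H]2c1c(OCc3ccccc3)cc(OCc3ccccc3)c2c1O[C@H](c1ccc(OCc3ccccc3)c(OCc3ccccc3)c1)[C@H](O)C2 | intermediate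
15 | epicatechin-(4β→8)-epicatechin-(4β→8)-epicatechin-(4β→8)-epicatechin | Oc1cc(O)c2c(c1)O[C@H](c1ccc(O)c(O)c1)[C@H](O)[C@H]2c1c(O)cc(O)c2c1O[C@H](c1ccc(O)c(O)c1)[C@H](O)[C@H]2c1c(O)cc(O)c2c1O[C@H](c1ccc(O)c(O)c1)[C@H](O)[C@H]2c1c(O)cc(O)c2c1O[C@H](c1ccc(O)c(O)c1)[C@H](O)C2 | target

**Count**

Total steps: 9.
Longest linear sequence: 8 (steps 1, 2, 3, 5, 6, 7, 8, 9).

**Steps most likely to fail**

Risk 1, step 7 (bears the label). Sequence control may be lost in four ways:
- decay of the waiting cation by proton loss before the next unit arrives;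
- transfer of the alkoxy or thio group from an incoming unit to the cation;
- leakage between the soft and the hard activation mode, for example through residual silver ion or unbuffered triflic acid;
- diversion of the sulfenyl promoter of the third cycle by the silyl ether left from the second.

Each of these would blur the chain length. The fallback uses known chemistry only. It is a convergent 2+2 assembly with isolation, in which the nucleophile is always present at the moment of activation. It sets out from 6, 5, 4 and 3. Compounds 6 and 5 are coupled with BF3·OEt2 in CH2Cl2 at −78 °C, which ionises only the C4–O bond, and the dimer thioether 8-Br-E-(4β→8)-E-4β-SXy F1 is isolated. Compound 4 is coupled with an excess of 3 under TMSOTf at −78 °C to give the uncapped dimer E-(4β→8)-E F2. The two dimers are then joined with dimethyl(methylthio)sulfonium tetrafluoroborate in CH2Cl2, with the uncapped dimer present from the start. This comes back to the route at 13.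

Risk 2, step 9. Cleavage of the sixteen benzyl ethers may stall through poisoning of the catalyst by traces of sulfur. Release of HBr at the free-phenol stage may also start acid-induced cleavage of interflavan bonds. The fallback separates the two reductions and sets out from 14. The bromine cap is removed first by bromine–lithium exchange (n-BuLi in excess, THF, −78 °C, then MeOH) to give the bromine-free hexadeca-O-benzyl tetramer tetrol F3. This compound can be purified free of halide and sulfur. It is then hydrogenolysed over Pd(OH)2/C under neutral conditions, coming back to the route at 15.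

Risk 3, step 3. Hydride abstraction next to the electron-withdrawing 3-acetoxy group may be sluggish, and forcing it invites over-oxidation at C4 or attack at C2. The fallback oxidises before acylation and sets out from 2. DDQ/2-ethoxyethanol on the free 3-alcohol gives 5,7,3′,4′-tetra-O-benzyl-4β-(2-ethoxyethoxy)epicatechin F4. This is acetylated (Ac2O, DMAP, pyridine) and comes back to the route at 4. The terminator 3 is still made from 2 by step 2.

**Further compounds**

F1 | step 7 | dimer thioether 8-Br-E-(4β→8)-E-4β-SXy | Brc1c(OCc3ccccc3)cc(OCc3ccccc3)c2c1O[C@H](c1ccc(OCc3ccccc3)c(OCc3ccccc3)c1)[C@H](OC(C)=O)[C@H]2c1c(OCc3ccccc3)cc(OCc3ccccc3)c2c1O[C@H](c1ccc(OCc3ccccc3)c(OCc3ccccc3)c1)[C@H](OC(C)=O)[C@H]2Sc1c(C)cccc1C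
F2 | step 7 | uncapped dimer E-(4β→8)-E (C8–H on the upper unit, C4H2 on the lower unit) | c1c(OCc3ccccc3)cc(OCc3ccccc3)c2c1O[C@H](c1ccc(OCc3ccccc3)c(OCc3ccccc3)c1)[C@H](OC(C)=O)[C@H]2c1c(OCc3ccccc3)cc(OCc3ccccc3)c2c1O[C@H](c1ccc(OCc3ccccc3)c(OCc3ccccc3)c1)[C@H](OC(C)=O)C2
F3 | step 9 | bromine-free hexadeca-O-benzyl tetramer tetrol (four free 3-OH) | c1c(OCc3ccccc3)cc(OCc3ccccc3)c2c1O[C@H](c1ccc(OCc3ccccc3)c(OCc3ccccc3)c1)[C@H](O)[C@H]2c1c(OCc3ccccc3)cc(OCc3ccccc3)c2c1O[C@H](c1ccc(OCc3ccccc3)c(OCc3ccccc3)c1)[C@H](O)[C@H]2c1c(OCc3ccccc3)cc(OCc3ccccc3)c2c1O[C@H](c1ccc(OCc3ccccc3)c(OCc3ccccc3)c1)[C@H](O)[C@H]2c1c(OCc3ccccc3)cc(OCc3ccccc3)c2c1O[C@H](c1ccc(OCc3ccccc3)c(OCc3ccccc3)c1)[C@H](O)C2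
F4 | step 3 | 5,7,3′,4′-tetra-O-benzyl-4β-(2-ethoxyethoxy)epicatechin (3-OH free) | c1c(OCc3ccccc3)cc(OCc3ccccc3)c2c1O[C@H](c1ccc(OCc3ccccc3)c(OCc3ccccc3)c1)[C@H](O)[C@H]2OCCOCC
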